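**Remark on the chemistry:** the target is achiral, so no stereocenter has to be set. Compounds 18 and 19 are drawn in their keto forms although both should exist largely as enol tautomers; 19 is a transient mixture of diastereomers that converges on aromatization. Iminium 2 is drawn as its chloride.

## Retrosynthetic overview

1. Target 21 ← benzyl ester 20 by hydrogenolysis of the ring B carboxyl protecting group.
2. Ring A of 20 is a folded tetraketide whose carboxyl carbon is already the depside ester carbonyl. In open-chain aryl 3,5,7-trioxododecanoate 18, chain C1 is that ester carbonyl, chain C2–C7 become ring A C1–C6, the C3 and C5 carbonyls become the two phenols, and C8–C12 is the pentyl group. The disconnection is the ring A C1–C6 bond (chain C2–C7), an aldol.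
3. 18 ← ring B phenol 8 + the acylketene 17 released thermally from diketo-dioxinone 16. The hindered ester C–O bond is thus made on an unhindered ketene carbon, before ring A exists.
4. 16 ← trimethyldioxinone 11 + acetyl chloride 12 + hexanoyl chloride 9 (two Claisen-type C-acylations). 8 ← olivetol 1 (formylation, differentiation of the two phenols, oxidation, benzyl ester).
5. Ring order: ring B is present from olivetol; ring A is closed in the penultimate step on the finished ester.

Key step: step 11

## Route

Step 1
Reactants: 1 olivetol (5-pentylbenzene-1,3-diol)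
Product: 3 2,4-dihydroxy-6-pentylbenzaldehyde, via aryl iminium chloride 2 (not isolated)
Conditions: POCl3, DMF, 0 °C to rt; then H2O, 50 °C
Reagents that add atoms: N,N-dimethylformamide CN(C)C=O; water O
Why: Vilsmeier–Haack formylation, in which the chloroiminium ion should attack the resorcinol carbon para to one hydroxyl and ortho to the other (between OH and pentyl), and hydrolysis of iminium 2 releases the aldehyde.

Step 2
Reactants: 3 2,4-dihydroxy-6-pentylbenzaldehyde
Product: 4 2-hydroxy-4-(methoxymethoxy)-6-pentylbenzaldehyde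
Conditions: MOMCl (1.1 equiv), iPr2NEt, CH2Cl2, 0 °C
Reagents that add atoms: chloromethyl methyl ether COCCl
Why: Selective O-alkylation (acetal formation) of the 4-hydroxyl, which is the more acidic phenol para to the aldehyde, while the 2-hydroxyl is held back by its hydrogen bond to the formyl oxygen.

Step 3
Reactants: 4 2-hydroxy-4-(methoxymethoxy)-6-pentylbenzaldehyde
Product: 5 2-methoxy-4-(methoxymethoxy)-6-pentylbenzaldehyde
Conditions: MeI, K2CO3, DMF, rt to 40 °C
Reagents that add atoms: iodomethane CI
Why: Williamson ether synthesis on the remaining chelated phenol, which as its potassium phenoxide in DMF should be methylated cleanly while the MOM acetal is inert to base.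

Step 4
Reactants: 5 2-methoxy-4-(methoxymethoxy)-6-pentylbenzaldehyde
Product: 6 2-methoxy-4-(methoxymethoxy)-6-pentylbenzoic acid
Conditions: NaClO2, NaH2PO4, 2-methyl-2-butene, t-BuOH/H2O, rt
Reagents that add atoms: sodium chlorite [Na+].[O-]Cl=O
Why: Pinnick oxidation of the aldehyde to the acid, with 2-methyl-2-butene scavenging hypochlorous acid so that the electron-rich ring is not chlorinated and the buffered medium sparing the MOM acetal.

Step 5
Reactants: 6 2-methoxy-4-(methoxymethoxy)-6-pentylbenzoic acid
Product: 7 benzyl 2-methoxy-4-(methoxymethoxy)-6-pentylbenzoate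
Conditions: BnBr, K2CO3, DMF, rt
Reagents that add atoms: benzyl bromide BrCc1ccccc1
Why: SN2 O-alkylation of the carboxylate, which makes the ester without any nucleophile having to attack the di-ortho-substituted acyl carbon.

Step 6
Reactants: 7 benzyl 2-methoxy-4-(methoxymethoxy)-6-pentylbenzoate
Product: 8 benzyl 4-hydroxy-2-methoxy-6-pentylbenzoate
Conditions: conc. HCl (cat.), MeOH/THF, 40 °C
Reagents that add atoms: none
Why: Acid-catalysed acetal exchange removes the MOM group as dimethoxymethane, while the benzyl ester, shielded by two ortho substituents, should resist transesterification.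

Step 7
Reactants: 9 hexanoyl chloride
Product: 10 N-methoxy-N-methylhexanamide
Conditions: MeNHOMe·HCl, Et3N (2.2 equiv), CH2Cl2, 0 °C to rt
Reagents that add atoms: N,O-dimethylhydroxylamine hydrochloride CNOC.Cl
Why: N-Acylation of the hydroxylamine by the acid chloride (Weinreb amide formation) is routine and gives an acyl donor that adds a carbanion only once.

Step 8
Reactants: 11 2,2,6-trimethyl-4H-1,3-dioxin-4-one; 12 acetyl chloride
Product: 14 2,2-dimethyl-6-(2-oxopropyl)-4H-1,3-dioxin-4-one, via lithium dienolate 13 (not isolated)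
Conditions: LiN(SiMe3)2 (2 equiv with 2 equiv of 11), THF, −78 °C; then 12 (1 equiv), −78 °C; cold 1 M HCl quench
Reagents that add atoms: none
Why: Vinylogous Claisen-type C-acylation of the dioxinone dienolate at its terminal (gamma) carbon, with the second equivalent of enolate absorbing the proton of the more acidic product and the excess 11 being recoverable.

Step 9
Reactants: 14 2,2-dimethyl-6-(2-oxopropyl)-4H-1,3-dioxin-4-one; 10 N-methoxy-N-methylhexanamide
Product: 16 6-(2,4-dioxononyl)-2,2-dimethyl-4H-1,3-dioxin-4-one, via dilithium dienolate 15 (not isolated)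
Conditions: LiN(iPr)2 (3 equiv), THF, −78 °C; then 10, −78 to −40 °C; cold 1 M HCl quench
Reagents that add atoms: none
Why: Claisen condensation of the dianion at its last-formed, most nucleophilic terminal carbon with the N-methoxy-N-methylamide, whose chelated tetrahedral adduct prevents a second addition.

Step 10
Reactants: 16 6-(2,4-dioxononyl)-2,2-dimethyl-4H-1,3-dioxin-4-one (1.3 equiv); 8 benzyl 4-hydroxy-2-methoxy-6-pentylbenzoate (1.0 equiv)
Product: 18 benzyl 2-methoxy-6-pentyl-4-[(3,5,7-trioxododecanoyl)oxy]benzoate, via acylketene dodec-1-ene-1,3,5,7-tetrone 17 (not isolated)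
Conditions: toluene (concentrated in 8), 110 °C, slow addition of 16; concentrate and use crude at once
Reagents that add atoms: none
Why: Thermal retro-hetero-Diels–Alder cycloreversion of the dioxinone expels acetone and gives acylketene 17, across which the phenol O–H of 8 adds, so the future hindered depside ester is formed at an unhindered sp carbon.

Step 11
Reactants: 18 benzyl 2-methoxy-6-pentyl-4-[(3,5,7-trioxododecanoyl)oxy]benzoate
Product: 20 benzyl 4-[(2,4-dihydroxy-6-pentylbenzoyl)oxy]-2-methoxy-6-pentylbenzoate, via cyclic aldol adduct 19 (not isolated)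
Conditions: Et3N (2 equiv), CH2Cl2, 0 °C to rt
Reagents that add atoms: none
Why: Et3N reversibly enolizes the chain, and although the C4 and C6 methylenes between two ketones are the more acidic sites, only the C2 enolate (between the aryl ester and the C3 ketone) has a ketone within six-membered reach, so it adds to the C7 ketone and forms the C2–C7 bond, which is the C1–C6 bond of ring A. Ring A closes in a 6-(enolendo)-exo-trig mode to aldol adduct 19, whose tertiary hydroxyl is lost by E1cB elimination, and tautomerization of the C3 and C5 carbonyls to phenols then makes the sequence irreversible. No stereocenter has to be controlled, because the two transient stereocenters of 19 are erased on aromatization. The step needs chemoselectivity for C–C closure at C7 over attack at the ester carbon C1, either by the C5 enol oxygen (pyranone formation) or by C6 (Claisen closure to an acylphloroglucinol), each of which would expel phenol 8. The substrate favours this because the reacting C2 enolate holds C1 as a non-electrophilic ester enolate (and the neutral form holds it as a hydrogen-bonded C3 enol ester), while a metal-free amine base in an aprotic, non-nucleophilic solvent avoids both the chelation that templates Claisen closure and solvolysis of the aryl ester. The closest known reaction type is the base-mediated aldol condensation–aromatization of alkyl 3,5,7-triketo esters obtained from diketo-dioxinones by acylketene trapping.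

Step 12
Reactants: 20 benzyl 4-[(2,4-dihydroxy-6-pentylbenzoyl)oxy]-2-methoxy-6-pentylbenzoate
Product: 21 4-[(2,4-dihydroxy-6-pentylbenzoyl)oxy]-2-methoxy-6-pentylbenzoic acid (target)
Conditions: H2 (1 atm), 10% Pd/C, EtOAc, rt
Reagents that add atoms: none
Why: Catalytic hydrogenolysis cleaves only the benzylic C–O bond of the benzyl ester, leaving the aryl depside ester, the methyl ether and the phenols untouched.

## Compound list

1 | olivetol (5-pentylbenzene-1,3-diol) | CCCCCc1cc(O)cc(O)c1 | starting material
2 | [(2,4-dihydroxy-6-pentylphenyl)methylidene]dimethylammonium chloride (not isolated) | CCCCCc1cc(O)cc(O)c1C=[N+](C)C.[Cl-] | intermediate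
3 | 2,4-dihydroxy-6-pentylbenzaldehyde | CCCCCc1cc(O)cc(O)c1C=O | intermediate
4 | 2-hydroxy-4-(methoxymethoxy)-6-pentylbenzaldehyde | CCCCCc1cc(OCOC)cc(O)c1C=O | intermediate
5 | 2-methoxy-4-(methoxymethoxy)-6-pentylbenzaldehyde | CCCCCc1cc(OCOC)cc(OC)c1C=O | intermediate
6 | 2-methoxy-4-(methoxymethoxy)-6-pentylbenzoic acid | CCCCCc1cc(OCOC)cc(OC)c1C(=O)O | intermediate
7 | benzyl 2-methoxy-4-(methoxymethoxy)-6-pentylbenzoate | CCCCCc1cc(OCOC)cc(OC)c1C(=O)OCc1ccccc1 | intermediate
8 | benzyl 4-hydroxy-2-methoxy-6-pentylbenzoate | CCCCCc1cc(O)cc(OC)c1C(=O)OCc1ccccc1 | intermediate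
9 | hexanoyl chloride | CCCCCC(=O)Cl | starting material
10 | N-methoxy-N-methylhexanamide | CCCCCC(=O)N(C)OC | intermediate
11 | 2,2,6-trimethyl-4H-1,3-dioxin-4-one | CC1=CC(=O)OC(C)(C)O1 | starting material
12 | acetyl chloride | CC(=O)Cl | starting material
13 | lithium 2,2-dimethyl-6-methylidene-6H-1,3-dioxin-4-olate (not isolated) | [Li+].C=C1C=C([O-])OC(C)(C)O1 | intermediate
14 | 2,2-dimethyl-6-(2-oxopropyl)-4H-1,3-dioxin-4-one | CC(=O)CC1=CC(=O)OC(C)(C)O1 | intermediate
15 | dilithium 2,2-dimethyl-6-(2-oxidoprop-2-en-1-ylidene)-6H-1,3-dioxin-4-olate (not isolated) | [Li+].[Li+].C=C([O-])C=C1C=C([O-])OC(C)(C)O1 | intermediate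
16 | 6-(2,4-dioxononyl)-2,2-dimethyl-4H-1,3-dioxin-4-one | CCCCCC(=O)CC(=O)CC1=CC(=O)OC(C)(C)O1 | intermediate
17 | dodec-1-ene-1,3,5,7-tetrone (acylketene, not isolated) | CCCCCC(=O)CC(=O)CC(=O)C=C=O | intermediate
18 | benzyl 2-methoxy-6-pentyl-4-[(3,5,7-trioxododecanoyl)oxy]benzoate | CCCCCC(=O)CC(=O)CC(=O)CC(=O)Oc1cc(CCCCC)c(C(=O)OCc2ccccc2)c(OC)c1 | intermediate
19 | benzyl 4-[(2-hydroxy-4,6-dioxo-2-pentylcyclohexane-1-carbonyl)oxy]-2-methoxy-6-pentylbenzoate (mixture of diastereomers, not isolated) | CCCCCC1(O)CC(=O)CC(=O)C1C(=O)Oc1cc(CCCCC)c(C(=O)OCc2ccccc2)c(OC)c1 | intermediate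
20 | benzyl 4-[(2,4-dihydroxy-6-pentylbenzoyl)oxy]-2-methoxy-6-pentylbenzoate | CCCCCc1cc(O)cc(O)c1C(=O)Oc1cc(CCCCC)c(C(=O)OCc2ccccc2)c(OC)c1 | intermediate
21 | 4-[(2,4-dihydroxy-6-pentylbenzoyl)oxy]-2-methoxy-6-pentylbenzoic acid | CCCCCc1cc(O)cc(O)c1C(=O)Oc1cc(CCCCC)c(C(=O)O)c(OC)c1 | target

## Step count and risks

Total step count: 12.
Longest linear sequence: 9 steps (steps 1–6, then 10, 11, 12). The dioxinone branch (steps 7–9) converges at step 10.

**Steps most likely to fail**

1. Step 11 (key step). The cyclization may be diverted toward attack at the activated aryl ester carbon, by the C5 enol oxygen or by C6, with expulsion of the ring B phenol. Dehydration of the aldol adduct may also stall.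
 Fallback: it sets out from 16 (with 8 as the coupling partner) and comes back at 21. The same aldol aromatization is run one stage earlier, on the dioxinone itself, where no phenoxide can be expelled. Treating 16 with Et3N in CH2Cl2 should give 7-hydroxy-2,2-dimethyl-5-pentyl-4H-1,3-benzodioxin-4-one F1. Benzylation (BnBr, K2CO3, DMF) would give 7-(benzyloxy)-2,2-dimethyl-5-pentyl-4H-1,3-benzodioxin-4-one F2. Opening of the acetonide with KOH in aqueous DMSO at 80 °C, with cold acidification, would give 4-(benzyloxy)-2-hydroxy-6-pentylbenzoic acid F3. Condensation of F3 with phenol 8 through the mixed anhydride ((CF3CO)2O, toluene, rt) would give benzyl 4-{[4-(benzyloxy)-2-hydroxy-6-pentylbenzoyl]oxy}-2-methoxy-6-pentylbenzoate F4. Hydrogenolysis of both benzyl groups (H2, 10% Pd/C, EtOAc) would then give 21 directly.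

2. Step 10. Capture of the acylketene by the weakly nucleophilic, para-acyl-substituted phenol may be too slow, so that intramolecular O-acylation of the ketene by its own C5 enol, ketene dimerization, or premature thermal cyclization of the product consumes the material.
 Fallback: it sets out from 3 (with 8 as the coupling partner) and comes back at 21, avoiding ketene chemistry altogether. Double benzylation of 3 (BnBr, K2CO3, DMF, 60 °C) would give 2,4-bis(benzyloxy)-6-pentylbenzaldehyde F5. Pinnick oxidation (NaClO2, NaH2PO4, 2-methyl-2-butene, t-BuOH/H2O) would give 2,4-bis(benzyloxy)-6-pentylbenzoic acid F6. Mixed-anhydride esterification with 8 ((CF3CO)2O, toluene, rt) would give benzyl 4-{[2,4-bis(benzyloxy)-6-pentylbenzoyl]oxy}-2-methoxy-6-pentylbenzoate F7. Global hydrogenolysis (H2, 10% Pd/C, EtOAc) would remove all three benzyl groups and give 21.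

3. Step 9. The dianion may be quenched by proton transfer from the enolizable amide or from the product, or it may be acylated on oxygen or at the internal carbon, so that conversion to the diketone is incomplete.
 Fallback: it sets out from 11 and comes back at 16, replacing the dianion Claisen by a soft-enolization acylation and a decarboxylation. Dienolate 13 (from 11 and LiN(SiMe3)2, THF, −78 °C) is acylated with allyl 3-chloro-3-oxopropanoate to give allyl 4-(2,2-dimethyl-4-oxo-4H-1,3-dioxin-6-yl)-3-oxobutanoate F8. C-Acylation of F8 at the doubly activated methylene with hexanoyl chloride 9 (MgCl2, pyridine, CH2Cl2, 0 °C) would give allyl 2-[(2,2-dimethyl-4-oxo-4H-1,3-dioxin-6-yl)acetyl]-3-oxooctanoate F9. Deallylation with Pd(PPh3)4 (zerovalent palladium, catalytic) and morpholine in THF, followed by spontaneous decarboxylation, would give 16.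

## Further compounds

F1 | step 11 | 7-hydroxy-2,2-dimethyl-5-pentyl-4H-1,3-benzodioxin-4-one | CCCCCc1cc(O)cc2OC(C)(C)OC(=O)c12
F2 | step 11 | 7-(benzyloxy)-2,2-dimethyl-5-pentyl-4H-1,3-benzodioxin-4-one | CCCCCc1cc(OCc3ccccc3)cc2OC(C)(C)OC(=O)c12
F3 | step 11 | 4-(benzyloxy)-2-hydroxy-6-pentylbenzoic acid | CCCCCc1cc(OCc2ccccc2)cc(O)c1C(=O)O
F4 | step 11 | benzyl 4-{[4-(benzyloxy)-2-hydroxy-6-pentylbenzoyl]oxy}-2-methoxy-6-pentylbenzoate | CCCCCc1cc(OCc2ccccc2)cc(O)c1C(=O)Oc1cc(CCCCC)c(C(=O)OCc2ccccc2)c(OC)c1
F5 | step 10 | 2,4-bis(benzyloxy)-6-pentylbenzaldehyde | CCCCCc1cc(OCc2ccccc2)cc(OCc2ccccc2)c1C=O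
F6 | step 10 | 2,4-bis(benzyloxy)-6-pentylbenzoic acid | CCCCCc1cc(OCc2ccccc2)cc(OCc2ccccc2)c1C(=O)O
F7 | step 10 | benzyl 4-{[2,4-bis(benzyloxy)-6-pentylbenzoyl]oxy}-2-methoxy-6-pentylbenzoate | CCCCCc1cc(OCc2ccccc2)cc(OCc2ccccc2)c1C(=O)Oc1cc(CCCCC)c(C(=O)OCc2ccccc2)c(OC)c1
F8 | step 9 | allyl 4-(2,2-dimethyl-4-oxo-4H-1,3-dioxin-6-yl)-3-oxobutanoate | C=CCOC(=O)CC(=O)CC1=CC(=O)OC(C)(C)O1
F9 | step 9 | allyl 2-[(2,2-dimethyl-4-oxo-4H-1,3-dioxin-6-yl)acetyl]-3-oxooctanoate | CCCCCC(=O)C(C(=O)OCC=C)C(=O)CC1=CC(=O)OC(C)(C)O1
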